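Retrosynthesis: the flavonol is cut at the ring C ether bond O1–C8a, then at C2–C3 (enolate acylation) and at C4–C4a (aryllithium acylation). This leaves a ring A fluoroarene, a benzyloxyacetyl unit and a chroman acid (ring B with its fused dihydropyran, ring D).
Enabling feature: C8a of ring A, the carbon that carries the ring C oxygen O1, is bonded to C4a and so sits ortho to the C4 ketone. A fluorine placed on C8a is therefore an SNAr leaving group that the far enolate oxygen of a 2-benzyloxy-1,3-diketone can displace.
Forward order: ring D is built first on methyl 4-hydroxybenzoate by a propargyl ether Claisen cyclisation. The ring A ketone comes from 1,3,5-trifluorobenzene. The two are joined by C-acylation, ring C closes last, then the protecting groups are removed.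
Stereochemistry: the only stereocentre (chroman C3, R) is set by a Jacobsen epoxidation of the chromene with the (R,R)-salen manganese catalyst. Benzylic hydrogenolysis of the epoxide leaves the C3–O bond untouched, and the alcohol is carried as a silyl ether.

Key step: step 13

Remark: in its diketo form, diketone 21 has a stereocentre at the central carbon and also exists as enol tautomers. It is carried as the mixture, because this carbon becomes sp2 (C3 of the flavonol) in step 13.

**Route**

Step 1
Reactants: 1 methyl 4-hydroxybenzoate; 2 3-chloro-3-methylbut-1-yne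
Product: 3 methyl 4-[(2-methylbut-3-yn-2-yl)oxy]benzoate
Conditions: K2CO3, KI, CuI (cat.), acetone, reflux
Reagents that add atoms: none
Why: Copper-assisted O-alkylation of a phenoxide by a tertiary propargylic chloride is the standard entry to aryl 1,1-dimethylpropargyl ethers, works well for electron-poor phenols, and leaves the ester untouched.

Step 2
Reactants: 3 methyl 4-[(2-methylbut-3-yn-2-yl)oxy]benzoate
Product: 4 methyl 2,2-dimethyl-2H-chromene-6-carboxylate
Conditions: PhNEt2, 190 °C
Reagents that add atoms: none
Why: Aromatic propargyl Claisen rearrangement, then 1,5-hydrogen shift and 6π-oxa-electrocyclisation, is the classical thermal 2,2-dimethylchromene synthesis, and the two equivalent ortho positions allow only one regioisomer.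

Step 3
Reactants: 4 methyl 2,2-dimethyl-2H-chromene-6-carboxylate
Product: 5 methyl (3R,4R)-3,4-epoxy-2,2-dimethylchroman-6-carboxylate
Conditions: (R,R)-(salen)MnCl [(R,R)-N,N'-bis(3,5-di-tert-butylsalicylidene)cyclohexane-1,2-diaminatomanganese chloride, trivalent manganese] (cat.), aq. NaOCl buffered to pH 11.3, 4-phenylpyridine N-oxide (cat.), CH2Cl2, 0 °C
Reagents that add atoms: sodium hypochlorite, [Na+].[O-]Cl
Why: Jacobsen epoxidation is at its best with 2,2-dimethylchromenes bearing an electron-withdrawing 6-substituent, and the (R,R)-catalyst should deliver oxygen to the alkene face that gives the (3R,4R)-epoxide, which fixes C3.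

Step 4
Reactants: 5 methyl (3R,4R)-3,4-epoxy-2,2-dimethylchroman-6-carboxylate
Product: 6 methyl (3R)-3-hydroxy-2,2-dimethylchroman-6-carboxylate
Conditions: H2 (1 atm), Pd/C, EtOAc, rt
Reagents that add atoms: none
Why: Palladium-catalysed hydrogenolysis of an aryl epoxide cleaves only the benzylic C4–O bond, so the C3–O bond and its R configuration are retained.

Step 5
Reactants: 6 methyl (3R)-3-hydroxy-2,2-dimethylchroman-6-carboxylate
Product: 7 methyl (3R)-3-(tert-butyldimethylsilyloxy)-2,2-dimethylchroman-6-carboxylate
Conditions: TBSOTf, 2,6-lutidine, CH2Cl2, 0 °C to rt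
Reagents that add atoms: tert-butyldimethylsilyl trifluoromethanesulfonate, CC(C)(C)[Si](C)(C)OS(=O)(=O)C(F)(F)F
Why: Silylation with the silyl triflate and a hindered pyridine base is the reliable way to protect a secondary alcohol next to a quaternary carbon.

Step 6
Reactants: 7 methyl (3R)-3-(tert-butyldimethylsilyloxy)-2,2-dimethylchroman-6-carboxylate
Product: 8 (3R)-3-(tert-butyldimethylsilyloxy)-2,2-dimethylchroman-6-carboxylic acid
Conditions: LiOH, THF/MeOH/H2O, 40 °C; then 1 M HCl to pH 4, 0 °C
Reagents that add atoms: lithium hydroxide, [Li+].[OH-]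
Why: Ester saponification by acyl substitution proceeds under conditions that a hindered secondary silyl ether tolerates.

Step 7
Reactants: 8 (3R)-3-(tert-butyldimethylsilyloxy)-2,2-dimethylchroman-6-carboxylic acid
Product: 9 (3R)-3-(tert-butyldimethylsilyloxy)-2,2-dimethylchroman-6-carbonyl chloride
Conditions: 1-chloro-N,N,2-trimethylprop-1-en-1-amine, CH2Cl2, 0 °C to rt; evaporate, use crude
Reagents that add atoms: 1-chloro-N,N,2-trimethylprop-1-en-1-amine, CC(C)=C(Cl)N(C)C
Why: The α-chloroenamine converts the acid into the acid chloride under neutral conditions, with an amide as the only by-product and no free HCl to endanger the silyl ether.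

Step 8
Reactants: 10 1,3,5-trifluorobenzene; 11 benzyl alcohol
Product: 13 1,3-bis(benzyloxy)-5-fluorobenzene, via 1-(benzyloxy)-3,5-difluorobenzene 12 (not isolated)
Conditions: 11 (2.1 equiv), NaH (2.1 equiv), NMP, 0 °C to rt; then 10 (1.0 equiv), rt to 100 °C, sealed vessel
Reagents that add atoms: benzyl alcohol (second equivalent), OCc1ccccc1
Why: Two successive nucleophilic aromatic substitutions of fluoride by sodium benzyloxide in a dipolar aprotic solvent, the first giving monoether 12 and the second consuming another equivalent of the alkoxide, should stop at the monofluoride because each alkoxy group introduced makes the ring less electrophilic.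

Step 9
Reactants: 13 1,3-bis(benzyloxy)-5-fluorobenzene
Product: 14 1,5-bis(benzyloxy)-2-bromo-3-fluorobenzene
Conditions: NBS, MeCN, 0 °C to rt, dark
Reagents that add atoms: N-bromosuccinimide, O=C1CCC(=O)N1Br
Why: Electrophilic aromatic bromination of a 5-substituted 1,3-dialkoxybenzene should go para to one alkoxy group (here the carbon next to fluorine), since the site between the two benzyloxy groups is flanked on both sides.

Step 10
Reactants: 15 benzyloxyacetyl chloride
Product: 16 2-(benzyloxy)-N-methoxy-N-methylacetamide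
Conditions: MeNH(OMe)·HCl, K2CO3, EtOAc/H2O, 0 °C to rt
Reagents that add atoms: N,O-dimethylhydroxylamine hydrochloride, CNOC.Cl
Why: Schotten–Baumann amidation of an acid chloride gives the Weinreb amide directly.

Step 11
Reactants: 14 1,5-bis(benzyloxy)-2-bromo-3-fluorobenzene; 16 2-(benzyloxy)-N-methoxy-N-methylacetamide
Product: 19 2-(benzyloxy)-1-[2,4-bis(benzyloxy)-6-fluorophenyl]ethan-1-one, via aryllithium 17 (not isolated), via tetrahedral lithium adduct 18 (not isolated)
Conditions: n-BuLi, THF, −78 °C; then 16, −78 to −40 °C; 1 M HCl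
Reagents that add atoms: none
Why: Bromine–lithium exchange at −78 °C is faster than benzylic deprotonation or loss of LiF, and the Weinreb ketone synthesis stops at the chelated tetrahedral adduct, so the ketone is released only on work-up.

Step 12
Reactants: 19 2-(benzyloxy)-1-[2,4-bis(benzyloxy)-6-fluorophenyl]ethan-1-one; 9 (3R)-3-(tert-butyldimethylsilyloxy)-2,2-dimethylchroman-6-carbonyl chloride
Product: 21 2-(benzyloxy)-1-[2,4-bis(benzyloxy)-6-fluorophenyl]-3-[(3R)-3-(tert-butyldimethylsilyloxy)-2,2-dimethylchroman-6-yl]propane-1,3-dione, via lithium enolate 20 (not isolated)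
Conditions: 19 (2.0 equiv), LiN(SiMe3)2 (2.1 equiv), toluene/THF, −78 °C; then 9 (1.0 equiv), −78 to −20 °C; AcOH
Reagents that add atoms: none
Why: Claisen-type C-acylation of a ketone lithium enolate by an acid chloride forms the C2–C3 bond, the second equivalent of enolate removes the acidic proton of the 1,3-diketone as it forms (the excess of 19 is recovered after the quench), and the uncontrolled centre at the central carbon is of no consequence.

Step 13
Reactants: 21 2-(benzyloxy)-1-[2,4-bis(benzyloxy)-6-fluorophenyl]-3-[(3R)-3-(tert-butyldimethylsilyloxy)-2,2-dimethylchroman-6-yl]propane-1,3-dione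
Product: 23 3,5,7-tris(benzyloxy)-2-[(3R)-3-(tert-butyldimethylsilyloxy)-2,2-dimethylchroman-6-yl]-4H-chromen-4-one, via potassium enolate 22 (not isolated)
Conditions: K2CO3, dry DMF, 80 °C
Reagents that add atoms: none
Why: K2CO3 deprotonates the 1,3-diketone, and the enolate oxygen on the ring B side adds to C8a, the fluorine-bearing carbon ortho to the ring A ketone, to give a Meisenheimer-type adduct whose charge is taken up by that ketone, after which fluoride is expelled and the O1–C8a bond is in place. The closest known reaction type is the base-mediated flavone synthesis by intramolecular O-arylation of 1-(2-haloaryl)-1,3-diketones, an SNAr addition–elimination. Ring C closes in a six-membered mode by attack of oxygen on a trigonal aromatic carbon (formally 6-exo-trig with respect to the C8a–C8 π bond), followed by rearomatisation. No stereocentre is formed, since the central carbon of 21 becomes the sp2 C3 of the flavonol, so its epimers and enol forms converge, and the chroman C3 centre is remote and not enolisable. The step needs O-arylation at one defined carbon, which is secured by the single fluoride ortho to the ketone and by geometry, since only the distal enolate oxygen reaches C8a through a six-membered transition state, while the central carbon and the proximal oxygen could only form four-membered rings. Both benzyloxy groups are meta to the fluoride and so do not push electron density onto the carbon under attack, and C3 already carries its oxygen, so no later oxidation is needed.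

Step 14
Reactants: 23 3,5,7-tris(benzyloxy)-2-[(3R)-3-(tert-butyldimethylsilyloxy)-2,2-dimethylchroman-6-yl]-4H-chromen-4-one
Product: 24 3,5,7-tris(benzyloxy)-2-[(3R)-3-hydroxy-2,2-dimethylchroman-6-yl]-4H-chromen-4-one
Conditions: Bu4NF (1 M in wet THF), THF, rt to 40 °C
Reagents that add atoms: none
Why: Fluoride-mediated desilylation is driven by the strength of the Si–F bond and leaves benzyl ethers and the chromone untouched.

Step 15
Reactants: 24 3,5,7-tris(benzyloxy)-2-[(3R)-3-hydroxy-2,2-dimethylchroman-6-yl]-4H-chromen-4-one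
Product: 25 3,5,7-trihydroxy-2-[(3R)-3-hydroxy-2,2-dimethylchroman-6-yl]-4H-chromen-4-one (CNP0411714.1)
Conditions: H2 (1 atm), Pd/C, EtOAc/MeOH, rt
Reagents that add atoms: none
Why: Catalytic hydrogenolysis removes the two aryl benzyl ethers and the C3 enol benzyl ether at atmospheric pressure, where the tetrasubstituted push–pull C2=C3 bond, the chroman ether and the secondary alcohol should not react.

**Compound list**

1 | methyl 4-hydroxybenzoate | COC(=O)c1ccc(O)cc1 | starting material
2 | 3-chloro-3-methylbut-1-yne | C#CC(C)(C)Cl | starting material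
3 | methyl 4-[(2-methylbut-3-yn-2-yl)oxy]benzoate | COC(=O)c1ccc(OC(C)(C)C#C)cc1 | intermediate
4 | methyl 2,2-dimethyl-2H-chromene-6-carboxylate | COC(=O)c1ccc2OC(C)(C)C=Cc2c1 | intermediate
5 | methyl (3R,4R)-3,4-epoxy-2,2-dimethylchroman-6-carboxylate | COC(=O)c1ccc2OC(C)(C)[C@@H]3O[C@@H]3c2c1 | intermediate
6 | methyl (3R)-3-hydroxy-2,2-dimethylchroman-6-carboxylate | COC(=O)c1ccc2OC(C)(C)[C@H](O)Cc2c1 | intermediate
7 | methyl (3R)-3-(tert-butyldimethylsilyloxy)-2,2-dimethylchroman-6-carboxylate | COC(=O)c1ccc2OC(C)(C)[C@H](O[Si](C)(C)C(C)(C)C)Cc2c1 | intermediate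
8 | (3R)-3-(tert-butyldimethylsilyloxy)-2,2-dimethylchroman-6-carboxylic acid | OC(=O)c1ccc2OC(C)(C)[C@H](O[Si](C)(C)C(C)(C)C)Cc2c1 | intermediate
9 | (3R)-3-(tert-butyldimethylsilyloxy)-2,2-dimethylchroman-6-carbonyl chloride | ClC(=O)c1ccc2OC(C)(C)[C@H](O[Si](C)(C)C(C)(C)C)Cc2c1 | intermediate
10 | 1,3,5-trifluorobenzene | Fc1cc(F)cc(F)c1 | starting material
11 | benzyl alcohol | OCc1ccccc1 | starting material
12 | 1-(benzyloxy)-3,5-difluorobenzene (product of the first substitution, formed in the flask) | Fc1cc(F)cc(OCc2ccccc2)c1 | intermediate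
13 | 1,3-bis(benzyloxy)-5-fluorobenzene | Fc1cc(OCc2ccccc2)cc(OCc2ccccc2)c1 | intermediate
14 | 1,5-bis(benzyloxy)-2-bromo-3-fluorobenzene | Fc1cc(OCc2ccccc2)cc(OCc2ccccc2)c1Br | intermediate
15 | benzyloxyacetyl chloride | O=C(Cl)COCc1ccccc1 | starting material
16 | 2-(benzyloxy)-N-methoxy-N-methylacetamide | CON(C)C(=O)COCc1ccccc1 | intermediate
17 | [2,4-bis(benzyloxy)-6-fluorophenyl]lithium (aryllithium, formed in the flask) | [Li]c1c(F)cc(OCc2ccccc2)cc1OCc1ccccc1 | intermediate
18 | lithium 2-(benzyloxy)-1-[2,4-bis(benzyloxy)-6-fluorophenyl]-1-[methoxy(methyl)amino]ethan-1-olate (tetrahedral lithium adduct, racemic, formed in the flask) | [Li]OC(COCc1ccccc1)(N(C)OC)c1c(F)cc(OCc2ccccc2)cc1OCc1ccccc1 | intermediate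
19 | 2-(benzyloxy)-1-[2,4-bis(benzyloxy)-6-fluorophenyl]ethan-1-one | O=C(COCc1ccccc1)c1c(F)cc(OCc2ccccc2)cc1OCc1ccccc1 | intermediate
20 | lithium (Z)-enolate of 19 (chelated, formed in the flask) | [Li]O/C(=C\OCc1ccccc1)c1c(F)cc(OCc2ccccc2)cc1OCc1ccccc1 | intermediate
21 | 2-(benzyloxy)-1-[2,4-bis(benzyloxy)-6-fluorophenyl]-3-[(3R)-3-(tert-butyldimethylsilyloxy)-2,2-dimethylchroman-6-yl]propane-1,3-dione (epimers at the central carbon and enol forms) | O=C(c1c(F)cc(OCc2ccccc2)cc1OCc1ccccc1)C(OCc1ccccc1)C(=O)c1ccc2OC(C)(C)[C@H](O[Si](C)(C)C(C)(C)C)Cc2c1 | intermediate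
22 | potassium enolate of 21 (U-shaped diketonate, formed in the flask) | [K+].[O-]/C(c1ccc2OC(C)(C)[C@H](O[Si](C)(C)C(C)(C)C)Cc2c1)=C(/OCc1ccccc1)C(=O)c1c(F)cc(OCc2ccccc2)cc1OCc1ccccc1 | intermediate
23 | 3,5,7-tris(benzyloxy)-2-[(3R)-3-(tert-butyldimethylsilyloxy)-2,2-dimethylchroman-6-yl]-4H-chromen-4-one | CC1(C)Oc2ccc(-c3oc4cc(OCc5ccccc5)cc(OCc5ccccc5)c4c(=O)c3OCc3ccccc3)cc2C[C@H]1O[Si](C)(C)C(C)(C)C | intermediate
24 | 3,5,7-tris(benzyloxy)-2-[(3R)-3-hydroxy-2,2-dimethylchroman-6-yl]-4H-chromen-4-one | CC1(C)Oc2ccc(-c3oc4cc(OCc5ccccc5)cc(OCc5ccccc5)c4c(=O)c3OCc3ccccc3)cc2C[C@H]1O | intermediate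
25 | 3,5,7-trihydroxy-2-[(3R)-3-hydroxy-2,2-dimethylchroman-6-yl]-4H-chromen-4-one (CNP0411714.1) | CC1(C)Oc2ccc(-c3oc4cc(O)cc(O)c4c(=O)c3O)cc2C[C@H]1O | target

**Step count and risks**

Total step count: 15. Longest linear sequence: 11 steps (steps 1 to 7, then 12 to 15, from methyl 4-hydroxybenzoate). The ring A branch (steps 8, 9 and 11, with step 10 feeding it) joins at step 12.

The three steps most likely to fail:

1. Step 12. The hindered α-alkoxy enolate may be acylated on oxygen instead of carbon, or may react so slowly that the acid chloride is lost to side reactions. The fallback forms the same C2–C3 bond at the aldehyde oxidation level. It sets out from ester 7 (with ketone 19) and comes back to the route at diketone 21. Reduction of 7 with i-Bu2AlH in CH2Cl2 at −78 °C would give [(3R)-3-(tert-butyldimethylsilyloxy)-2,2-dimethylchroman-6-yl]methanol F1. Oxidation with MnO2 in CH2Cl2 would give (3R)-3-(tert-butyldimethylsilyloxy)-2,2-dimethylchroman-6-carbaldehyde F2. Aldol addition of lithium enolate 20 to F2 in THF at −78 °C would give 2-(benzyloxy)-1-[2,4-bis(benzyloxy)-6-fluorophenyl]-3-[(3R)-3-(tert-butyldimethylsilyloxy)-2,2-dimethylchroman-6-yl]-3-hydroxypropan-1-one F3 as a mixture of diastereomers. A Dess–Martin oxidation of F3 would then give 21.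

2. Step 13. The addition–elimination may be slow, because ring A is electron-rich and its ketone is twisted out of the ring plane by two ortho substituents. That would leave time for retro-Claisen cleavage of the diketone by traces of water, or for loss of the silyl ether to the liberated fluoride. Loss of the silyl group alone is harmless, since it leads to 24. The fallback keeps the same ring closure but activates ring A with two further fluorines and introduces the benzyl ethers afterwards. It sets out from 1,3,5-trifluorobenzene 10, Weinreb amide 16 and acid chloride 9, and comes back at 23. Deprotonation of 10 with n-BuLi in THF at −78 °C would give 2,4,6-trifluorophenyllithium F4, which with 16 would give 2-(benzyloxy)-1-(2,4,6-trifluorophenyl)ethan-1-one F5. Its lithium (Z)-enolate F6 (LiN(SiMe3)2, THF, −78 °C) would be acylated by 9 to 2-(benzyloxy)-3-[(3R)-3-(tert-butyldimethylsilyloxy)-2,2-dimethylchroman-6-yl]-1-(2,4,6-trifluorophenyl)propane-1,3-dione F7. K2CO3 in DMF would close ring C at either of the two equivalent ortho fluorides to give 3-(benzyloxy)-2-[(3R)-3-(tert-butyldimethylsilyloxy)-2,2-dimethylchroman-6-yl]-5,7-difluoro-4H-chromen-4-one F8. Two equivalents of benzyl alcohol 11 with NaH in DMF would then replace the C5 and C7 fluorides, which lie ortho and para to the C4 carbonyl, to give 23.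

3. Step 11. The ortho-fluoro aryllithium may lose LiF to an aryne on warming, or may deprotonate the amide instead of adding to it, because the carbanion is flanked by two substituents. The fallback makes the ring A carbanion as a magnesium reagent and traps it at the aldehyde oxidation level. It sets out from bromide 14 and comes back at ketone 19. Bromine–magnesium exchange with i-PrMgCl·LiCl in THF at −15 °C would give [2,4-bis(benzyloxy)-6-fluorophenyl]magnesium chloride F9. Addition to commercial benzyloxyacetaldehyde would give racemic 2-(benzyloxy)-1-[2,4-bis(benzyloxy)-6-fluorophenyl]ethan-1-ol F10. A Dess–Martin oxidation of F10 would give 19.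

Further compounds
F1 | step 12 | [(3R)-3-(tert-butyldimethylsilyloxy)-2,2-dimethylchroman-6-yl]methanol | OCc1ccc2OC(C)(C)[C@H](O[Si](C)(C)C(C)(C)C)Cc2c1
F2 | step 12 | (3R)-3-(tert-butyldimethylsilyloxy)-2,2-dimethylchroman-6-carbaldehyde | O=Cc1ccc2OC(C)(C)[C@H](O[Si](C)(C)C(C)(C)C)Cc2c1
F3 | step 12 | 2-(benzyloxy)-1-[2,4-bis(benzyloxy)-6-fluorophenyl]-3-[(3R)-3-(tert-butyldimethylsilyloxy)-2,2-dimethylchroman-6-yl]-3-hydroxypropan-1-one | O=C(c1c(F)cc(OCc2ccccc2)cc1OCc1ccccc1)C(OCc1ccccc1)C(O)c1ccc2OC(C)(C)[C@H](O[Si](C)(C)C(C)(C)C)Cc2c1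
F4 | step 13 | 2,4,6-trifluorophenyllithium | [Li]c1c(F)cc(F)cc1F
F5 | step 13 | 2-(benzyloxy)-1-(2,4,6-trifluorophenyl)ethan-1-one | O=C(COCc1ccccc1)c1c(F)cc(F)cc1F
F6 | step 13 | lithium (Z)-enolate of 2-(benzyloxy)-1-(2,4,6-trifluorophenyl)ethan-1-one | [Li]O/C(=C\OCc1ccccc1)c1c(F)cc(F)cc1F
F7 | step 13 | 2-(benzyloxy)-3-[(3R)-3-(tert-butyldimethylsilyloxy)-2,2-dimethylchroman-6-yl]-1-(2,4,6-trifluorophenyl)propane-1,3-dione | O=C(c1c(F)cc(F)cc1F)C(OCc1ccccc1)C(=O)c1ccc2OC(C)(C)[C@H](O[Si](C)(C)C(C)(C)C)Cc2c1
F8 | step 13 | 3-(benzyloxy)-2-[(3R)-3-(tert-butyldimethylsilyloxy)-2,2-dimethylchroman-6-yl]-5,7-difluoro-4H-chromen-4-one | CC1(C)Oc2ccc(-c3oc4cc(F)cc(F)c4c(=O)c3OCc3ccccc3)cc2C[C@H]1O[Si](C)(C)C(C)(C)C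
F9 | step 11 | [2,4-bis(benzyloxy)-6-fluorophenyl]magnesium chloride | Cl[Mg]c1c(F)cc(OCc2ccccc2)cc1OCc1ccccc1
F10 | step 11 | 2-(benzyloxy)-1-[2,4-bis(benzyloxy)-6-fluorophenyl]ethan-1-ol (racemic) | OC(COCc1ccccc1)c1c(F)cc(OCc2ccccc2)cc1OCc1ccccc1
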